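**Plan**
- Cuts: first the depside ester bond (ring A carboxyl carbon to O4 of ring B); then, in each benzoate ring, C1–C6 and C2–C3, which leads back to dimethyl malonate and one E-enone; the enone C3=C4 bond is a Wittig cut.
- Enabling feature: each ring is a 6-substituted 2,4-dioxygenated benzoate (C1 carboxyl between O2 and the C6 arm, O4 meta to O2), the dehydro form of a 2,4-dioxocyclohexane-1-carboxylate; in ring A only O4, the vinylogous-acid oxygen, is a methyl ether.
- Forward: one Michael–Dieckmann annulation gives the saturated ring 9 for both halves. Ring A is aromatised with I2–MeOH, which sets the O4-methyl in the same operation; ring B is aromatised with Br2–DMF and carried as its isocoumarin while its two oxygens are differentiated.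
- The halves are joined by Steglich esterification; ketal hydrolysis and a final neutral hydrogenolysis release the depside.
- Stereochemistry: the target has no stereocentre; the two centres formed in the annulation are uncontrolled and erased on aromatisation, and the E-alkene of the enone (from the stabilised ylide) is consumed in the key step.

Key step: step 4

Remark on the chemistry: the dioxolane is not expected to survive the HI or HBr released on aromatisation, so its loss is planned for. On ring A it is restored before isolation, because the free ketone would sit next to the carboxyl that is later activated; on ring B it is replaced by the isocoumarin enol lactone.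

**Route**

Step 1
Reactants: 1 methyl 3-oxooctanoate, 2 ethylene glycol
Product: 3 methyl (2-pentyl-1,3-dioxolan-2-yl)acetate
Conditions: TsOH·H2O (cat.), toluene, reflux, Dean–Stark
Reagents that add atoms: none
Why: Acid-catalysed ketalisation with azeotropic removal of water is the standard protection of the ketone of a β-keto ester and leaves the ester untouched.

Step 2
Reactants: 3 methyl (2-pentyl-1,3-dioxolan-2-yl)acetate
Product: 4 (2-pentyl-1,3-dioxolan-2-yl)acetaldehyde
Conditions: i-Bu2AlH (1.1 equiv), CH2Cl2, −78 °C; MeOH, then aq. KNaC4H4O6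
Reagents that add atoms: none
Why: Partial ester reduction by i-Bu2AlH at −78 °C should stop at the aluminium hemiacetal, here stabilised by chelation to a dioxolane oxygen, and the crude aldehyde is used at once because acid or base would eliminate the β-ketal oxygen.

Step 3
Reactants: 4 (2-pentyl-1,3-dioxolan-2-yl)acetaldehyde, 5 1-(triphenylphosphoranylidene)propan-2-one
Product: 6 (E)-5-(2-pentyl-1,3-dioxolan-2-yl)pent-3-en-2-one
Conditions: CH2Cl2, rt to 40 °C
Reagents that add atoms: none
Why: Wittig olefination with the stabilised acetonyl ylide is essentially neutral, so the β-ketal aldehyde should not eliminate, and stabilised ylides give the E-enone.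

Step 4
Reactants: 6 (E)-5-(2-pentyl-1,3-dioxolan-2-yl)pent-3-en-2-one, 7 dimethyl malonate
Product: 9 methyl 2,4-dioxo-6-[(2-pentyl-1,3-dioxolan-2-yl)methyl]cyclohexane-1-carboxylate (racemic; mixture of diastereomers and enol forms), via Michael adduct 8 (not isolated)
Conditions: NaOMe (1.05 equiv), MeOH, 0 °C, then reflux; cold 1 M HCl to pH 3–4
Reagents that add atoms: none
Why: Sodium dimethyl malonate adds 1,4 to the E-enone (Michael addition, forming C1–C6 of the future ring); after proton transfer the methyl-ketone enolate attacks one malonate ester carbonyl (Claisen/Dieckmann condensation, forming C2–C3) and expels methoxide, the sequence being pulled forward by formation of the stabilised 1,3-dione enolate. The closest known reaction type is the malonate–enone Michael–Claisen synthesis of 6-alkyl-2,4-dioxocyclohexanecarboxylates. The one ring closes in a 6-exo-trig (enolexo) mode. Two stereocentres arise (C1 and C6) but neither is controlled or needed: C1 is epimerisable, the trans isomer and its enol forms should dominate, and both centres vanish on aromatisation. The step needs conjugate addition to outrun γ-deprotonation of the enone (which would eject a dioxolane oxygen) and needs a single Claisen regiochemistry; the first is secured by the soft, fully pre-formed malonate anion meeting an unhindered β-carbon at 0 °C, the second by the substrate, since only the methyl carbon of the ketone can reach an ester carbonyl through a six-membered transition state.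

Step 5
Reactants: 9 methyl 2,4-dioxo-6-[(2-pentyl-1,3-dioxolan-2-yl)methyl]cyclohexane-1-carboxylate, 2 ethylene glycol
Product: 11 methyl 2-hydroxy-4-methoxy-6-[(2-pentyl-1,3-dioxolan-2-yl)methyl]benzoate, via keto ester 10 (not isolated)
Conditions: I2 (2.2 equiv), MeOH, reflux; aq. Na2S2O3/NaHCO3 work-up; then 2, HC(OMe)3, TsOH·H2O (cat.), CH2Cl2, rt
Reagents that add atoms: methanol, CO
Why: In the iodine–methanol aromatisation of 2,4-dioxocyclohexanecarboxylates, methanol etherifies only the unchelated C4 vinylogous-acid position and iodination/loss of HI across C5–C6 gives the 2-hydroxy-4-methoxybenzoate; because the HI formed strips or exchanges the dioxolane, the crude ketone is re-ketalised under mild orthoformate conditions so that a single compound is isolated.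

Step 6
Reactants: 11 methyl 2-hydroxy-4-methoxy-6-[(2-pentyl-1,3-dioxolan-2-yl)methyl]benzoate
Product: 12 methyl 2-(benzyloxy)-4-methoxy-6-[(2-pentyl-1,3-dioxolan-2-yl)methyl]benzoate
Conditions: BnBr, K2CO3, DMF, 60 °C
Reagents that add atoms: benzyl bromide, BrCc1ccccc1
Why: Williamson benzylation of the chelated salicylate hydroxyl is routine in warm DMF, and with the ketone masked there is no enolisable site to C-alkylate.

Step 7
Reactants: 12 methyl 2-(benzyloxy)-4-methoxy-6-[(2-pentyl-1,3-dioxolan-2-yl)methyl]benzoate
Product: 13 2-(benzyloxy)-4-methoxy-6-[(2-pentyl-1,3-dioxolan-2-yl)methyl]benzoic acid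
Conditions: KOH, DMSO–H2O, 90 °C; cold 1 M HCl to pH 3–4
Reagents that add atoms: potassium hydroxide, [K+].[OH-]
Why: Saponification of the doubly ortho-substituted methyl ester needs hot KOH in aqueous DMSO, to which benzyl ether and dioxolane are inert, and cold acidification with immediate extraction should spare the ketal.

Step 8
Reactants: 9 methyl 2,4-dioxo-6-[(2-pentyl-1,3-dioxolan-2-yl)methyl]cyclohexane-1-carboxylate
Product: 15 6,8-dihydroxy-3-pentyl-1H-isochromen-1-one (the isocoumarin), via keto resorcylate 14 (not isolated)
Conditions: Br2 (1.0 equiv), DMF, 0 °C then 80 °C; 1 M HCl work-up; then TsOH·H2O, toluene, reflux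
Reagents that add atoms: water, O
Why: Bromination of the dione enol in DMF followed by thermal loss of HBr is the standard aromatisation of 6-alkyl-2,4-dioxocyclohexanecarboxylates to resorcylates; the acid unmasks the ketone and TsOH in hot toluene drives enol-lactonisation onto the chelated ester, so all ketal and ketone species should funnel into the isocoumarin, in which ketone and carboxyl protect each other.

Step 9
Reactants: 15 6,8-dihydroxy-3-pentyl-1H-isochromen-1-one
Product: 16 8-hydroxy-1-oxo-3-pentyl-1H-isochromen-6-yl 4-methylbenzenesulfonate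
Conditions: TsCl (1.05 equiv), Et3N, THF, 0 °C
Reagents that add atoms: 4-methylbenzenesulfonyl chloride, Cc1ccc(S(Cl)(=O)=O)cc1
Why: The 8-hydroxyl is hydrogen-bonded to the lactone carbonyl and much less acidic, so sulfonylation with one equivalent of TsCl and a tertiary amine should take the free 6-hydroxyl only.

Step 10
Reactants: 16 8-hydroxy-1-oxo-3-pentyl-1H-isochromen-6-yl 4-methylbenzenesulfonate
Product: 17 8-methoxy-1-oxo-3-pentyl-1H-isochromen-6-yl 4-methylbenzenesulfonate
Conditions: MeI, K2CO3, acetone, reflux
Reagents that add atoms: methyl iodide, CI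
Why: Williamson methylation of the remaining chelated hydroxyl; the aryl tosylate and the enol lactone are stable to anhydrous K2CO3 and the isocoumarin has no enolisable carbon to C-methylate.

Step 11
Reactants: 17 8-methoxy-1-oxo-3-pentyl-1H-isochromen-6-yl 4-methylbenzenesulfonate
Product: 18 4-hydroxy-2-methoxy-6-(2-oxoheptyl)benzoic acid
Conditions: KOH, EtOH–H2O, reflux; cold 2 M HCl to pH 2
Reagents that add atoms: potassium hydroxide, [K+].[OH-]
Why: Hot aqueous KOH opens the isocoumarin to the keto carboxylate and cleaves the aryl sulfonate at sulfur in the same operation, a classical isocoumarin-to-keto-acid hydrolysis that avoids saponifying a hindered benzoate.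

Step 12
Reactants: 18 4-hydroxy-2-methoxy-6-(2-oxoheptyl)benzoic acid
Product: 19 benzyl 4-hydroxy-2-methoxy-6-(2-oxoheptyl)benzoate
Conditions: BnBr (1.05 equiv), KHCO3, DMF, rt
Reagents that add atoms: benzyl bromide, BrCc1ccccc1
Why: KHCO3 deprotonates only the carboxylic acid, so SN2 alkylation by benzyl bromide should give the benzyl ester and leave the phenol free.

Step 13
Reactants: 13 2-(benzyloxy)-4-methoxy-6-[(2-pentyl-1,3-dioxolan-2-yl)methyl]benzoic acid, 19 benzyl 4-hydroxy-2-methoxy-6-(2-oxoheptyl)benzoate
Product: 20 benzyl 4-({2-(benzyloxy)-4-methoxy-6-[(2-pentyl-1,3-dioxolan-2-yl)methyl]benzoyl}oxy)-2-methoxy-6-(2-oxoheptyl)benzoate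
Conditions: DCC, DMAP (cat.), CH2Cl2, 0 °C to rt
Reagents that add atoms: none
Why: In this Steglich esterification DMAP relays the O-acylisourea as an acylpyridinium that the unhindered phenol of 19 attacks, and the masked ring A ketone cannot enol-lactonise onto the activated carboxyl.

Step 14
Reactants: 20 benzyl 4-({2-(benzyloxy)-4-methoxy-6-[(2-pentyl-1,3-dioxolan-2-yl)methyl]benzoyl}oxy)-2-methoxy-6-(2-oxoheptyl)benzoate
Product: 21 benzyl 4-{[2-(benzyloxy)-4-methoxy-6-(2-oxoheptyl)benzoyl]oxy}-2-methoxy-6-(2-oxoheptyl)benzoate
Conditions: 1 M HCl, THF, rt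
Reagents that add atoms: water, O
Why: Dilute aqueous acid hydrolyses a ketone dioxolane at room temperature while benzyl ether, benzyl ester and the hindered aryl ester are stable, and the still-benzylated O2 keeps the depside carbonyl unactivated towards the freed enol.

Step 15
Reactants: 21 benzyl 4-{[2-(benzyloxy)-4-methoxy-6-(2-oxoheptyl)benzoyl]oxy}-2-methoxy-6-(2-oxoheptyl)benzoate
Product: 22 4-{[2-hydroxy-4-methoxy-6-(2-oxoheptyl)benzoyl]oxy}-2-methoxy-6-(2-oxoheptyl)benzoic acid (CNP0177576.0)
Conditions: H2 (1 atm), 10% Pd/C, EtOAc, rt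
Reagents that add atoms: none
Why: Hydrogenolysis over Pd/C cleaves the benzyl ether and the benzyl ester together under neutral conditions that the aryl ester and both ketones tolerate, so the heat- and acid-sensitive depside is released in the mildest step.

**Compound list**
1 | methyl 3-oxooctanoate | CCCCCC(=O)CC(=O)OC | starting material
2 | ethylene glycol | OCCO | starting material
3 | methyl (2-pentyl-1,3-dioxolan-2-yl)acetate | CCCCCC1(CC(=O)OC)OCCO1 | intermediate
4 | (2-pentyl-1,3-dioxolan-2-yl)acetaldehyde | CCCCCC1(CC=O)OCCO1 | intermediate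
5 | 1-(triphenylphosphoranylidene)propan-2-one | CC(=O)C=P(c1ccccc1)(c1ccccc1)c1ccccc1 | starting material
6 | (E)-5-(2-pentyl-1,3-dioxolan-2-yl)pent-3-en-2-one | CC(=O)/C=C/CC1(CCCCC)OCCO1 | intermediate
7 | dimethyl malonate | COC(=O)CC(=O)OC | starting material
8 | dimethyl 2-[4-oxo-1-(2-pentyl-1,3-dioxolan-2-yl)pentan-2-yl]propanedioate (racemic Michael adduct) | COC(=O)C(C(=O)OC)C(CC(C)=O)CC1(CCCCC)OCCO1 | intermediate (not isolated)
9 | methyl 2,4-dioxo-6-[(2-pentyl-1,3-dioxolan-2-yl)methyl]cyclohexane-1-carboxylate (racemic, diastereomer and enol mixture) | COC(=O)C1C(=O)CC(=O)CC1CC1(CCCCC)OCCO1 | intermediate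
10 | methyl 2-hydroxy-4-methoxy-6-(2-oxoheptyl)benzoate | CCCCCC(=O)Cc1cc(OC)cc(O)c1C(=O)OC | intermediate (not isolated)
11 | methyl 2-hydroxy-4-methoxy-6-[(2-pentyl-1,3-dioxolan-2-yl)methyl]benzoate | CCCCCC1(Cc2cc(OC)cc(O)c2C(=O)OC)OCCO1 | intermediate
12 | methyl 2-(benzyloxy)-4-methoxy-6-[(2-pentyl-1,3-dioxolan-2-yl)methyl]benzoate | CCCCCC1(Cc2cc(OC)cc(OCc3ccccc3)c2C(=O)OC)OCCO1 | intermediate
13 | 2-(benzyloxy)-4-methoxy-6-[(2-pentyl-1,3-dioxolan-2-yl)methyl]benzoic acid | CCCCCC1(Cc2cc(OC)cc(OCc3ccccc3)c2C(=O)O)OCCO1 | intermediate
14 | methyl 2,4-dihydroxy-6-(2-oxoheptyl)benzoate | CCCCCC(=O)Cc1cc(O)cc(O)c1C(=O)OC | intermediate (not isolated)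
15 | 6,8-dihydroxy-3-pentyl-1H-isochromen-1-one | CCCCCC1=Cc2cc(O)cc(O)c2C(=O)O1 | intermediate
16 | 8-hydroxy-1-oxo-3-pentyl-1H-isochromen-6-yl 4-methylbenzenesulfonate | CCCCCC1=Cc2cc(OS(=O)(=O)c3ccc(C)cc3)cc(O)c2C(=O)O1 | intermediate
17 | 8-methoxy-1-oxo-3-pentyl-1H-isochromen-6-yl 4-methylbenzenesulfonate | CCCCCC1=Cc2cc(OS(=O)(=O)c3ccc(C)cc3)cc(OC)c2C(=O)O1 | intermediate
18 | 4-hydroxy-2-methoxy-6-(2-oxoheptyl)benzoic acid | CCCCCC(=O)Cc1cc(O)cc(OC)c1C(=O)O | intermediate
19 | benzyl 4-hydroxy-2-methoxy-6-(2-oxoheptyl)benzoate | CCCCCC(=O)Cc1cc(O)cc(OC)c1C(=O)OCc1ccccc1 | intermediate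
20 | benzyl 4-({2-(benzyloxy)-4-methoxy-6-[(2-pentyl-1,3-dioxolan-2-yl)methyl]benzoyl}oxy)-2-methoxy-6-(2-oxoheptyl)benzoate | CCCCCC(=O)Cc1cc(OC(=O)c2c(OCc3ccccc3)cc(OC)cc2CC2(CCCCC)OCCO2)cc(OC)c1C(=O)OCc1ccccc1 | intermediate
21 | benzyl 4-{[2-(benzyloxy)-4-methoxy-6-(2-oxoheptyl)benzoyl]oxy}-2-methoxy-6-(2-oxoheptyl)benzoate | CCCCCC(=O)Cc1cc(OC(=O)c2c(OCc3ccccc3)cc(OC)cc2CC(=O)CCCCC)cc(OC)c1C(=O)OCc1ccccc1 | intermediate
22 | 4-{[2-hydroxy-4-methoxy-6-(2-oxoheptyl)benzoyl]oxy}-2-methoxy-6-(2-oxoheptyl)benzoic acid | CCCCCC(=O)Cc1cc(OC)cc(O)c1C(=O)Oc1cc(CC(=O)CCCCC)c(C(=O)O)c(OC)c1 | target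

**Step count and risks**

Total steps: 15. Longest linear sequence: 12 (steps 1–4, 8–12, 13–15).

Steps most likely to fail:

1. Step 4. The enone may be deprotonated at its γ-carbon with β-elimination of a ketal oxygen before the malonate adds, or the sequence may stall at the Michael adduct. Fallback: exchange the roles of the partners. Setting out from aldehyde 4, olefination with Ph3P=CHCO2Me should give methyl (E)-4-(2-pentyl-1,3-dioxolan-2-yl)but-2-enoate F1, a weaker γ-acid than the enone. Methyl acetoacetate and NaOMe in MeOH would add to its β-carbon to give, in the flask, dimethyl 2-acetyl-3-[(2-pentyl-1,3-dioxolan-2-yl)methyl]pentanedioate F2, whose acetyl methyl closes onto the distal ester. The product is compound 9, where the route is rejoined.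

2. Step 5. Etherification may also take the chelated O2 or remain incomplete, and material may be lost to enol-lactonisation while the ketone is unmasked between the two stages. Fallback: separate aromatisation from methylation. Setting out from 9, the Br2–DMF aromatisation of step 8 would be stopped after the aqueous acid work-up and keto resorcylate 14 isolated. One equivalent of MeI with K2CO3 in acetone at rt should methylate only the unchelated 4-hydroxyl to give keto ester 10, which is re-ketalised as in the second stage of step 5 to rejoin the route at 11. This fallback makes no compound outside the list (F0).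

3. Step 13. The O-acylisourea of the doubly ortho-substituted acid may rearrange to the N-acylurea faster than it transfers the acyl group. Fallback: use an isolated acyl donor and a pre-formed phenoxide. Setting out from 13, cyanuric fluoride and pyridine in CH2Cl2 should give 2-(benzyloxy)-4-methoxy-6-[(2-pentyl-1,3-dioxolan-2-yl)methyl]benzoyl fluoride F3, small enough to be attacked despite the ortho substituents. Reaction with phenol 19 and Cs2CO3 in MeCN would rejoin the route at 20.

**Further compounds**
F1 | step 4 | methyl (E)-4-(2-pentyl-1,3-dioxolan-2-yl)but-2-enoate | COC(=O)/C=C/CC1(CCCCC)OCCO1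
F2 | step 4 | dimethyl 2-acetyl-3-[(2-pentyl-1,3-dioxolan-2-yl)methyl]pentanedioate | COC(=O)CC(CC1(CCCCC)OCCO1)C(C(C)=O)C(=O)OC
F0 | step 5 | none | none
F3 | step 13 | 2-(benzyloxy)-4-methoxy-6-[(2-pentyl-1,3-dioxolan-2-yl)methyl]benzoyl fluoride | CCCCCC1(Cc2cc(OC)cc(OCc3ccccc3)c2C(F)=O)OCCO1
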